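Every step that spends a reagent releases one released group, and the capture of mono adduct by released group spends no reagent, so c(reagent) + c(released group) falls by capture and by no other step.

    starting material + reagent → mono adduct + released group (k1 = 3.0 M⁻¹ s⁻¹)
    starting material + reagent → other mono adduct + released group (k2 = 0.12 M⁻¹ s⁻¹)
    reagent + mono adduct → double product + released group (k3 = 1.4 M⁻¹ s⁻¹)
    reagent + other mono adduct → double product + released group (k4 = 1.4 M⁻¹ s⁻¹)
    mono adduct + released group → side product (k5 = 6.4 M⁻¹ s⁻¹)

starting material 5.0 mM; reagent 1.10 equiv; time 2.5 h

- which holds at 2.5 h: what has brought the reaction to rest, or that it has not come to rest (all of the starting material has reacted / it is still moving / the reagent has run out first)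
- share of the starting material used up at 2.5 h

I followed one molecule. At the start, starting material went to mono adduct 25 times faster than to other mono adduct, so I dropped that branch. Even that slower step, taken alone at the charged concentrations, gave a half-life of 0.29 h, shorter than the 2.5 h allowed, so I did not expect time to stop this flask.

That left the fork of a mono adduct: it meets reagent at 1.4 M⁻¹ s⁻¹ times c(reagent), or released group at 6.4 M⁻¹ s⁻¹ times c(released group). As an estimate I held the sum at the reagent charge, setting capture aside, which put the tie of these two rates where a fraction of the reagent equal to 1.4 M⁻¹ s⁻¹ over the sum of the two constants was spent. I called this the tie share, 17.9%. As a rough bet, I let the same ratio stand for the share of mono adducts going on to double product, each costing a second reagent. One starting material used then cost 1.18 reagent, more than the 1.10 equiv charged. The reagent, as limiting reagent, should therefore give out first, at 93.2% conversion.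

The forecast said that the reagent has run out first, with 91% of the starting material used: “the reagent should be gone with a little starting material left”.

In the simulated flask the reagent has run out first, with 93.6% of the starting material used and 0% of the reagent left at 2.50 h. It then held 16.4% double product, which reads as a price of 1.18 reagent per starting material used, against my 1.18. Put on the neighbouring flask charged with 0.660 equiv of reagent, all else the same, my price gives 55.9% conversion. That flask reached 59.3%, with 6.66% double product at 2.50 h.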